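## Structural features

Compound 26 is a daucane-type sesquiterpenoid ester on a bicyclo[5.3.0]decane. A cycloheptane (C1, C2, C3, C4, C5, C9, C10) and a cyclopentane (C4, C5, C6, C7, C8) share the C4–C5 bond. C1 carries an exocyclic methylene, C3 the 3-methylbutanoate, C5 an angular methyl group, C8 a hydroxyl and an isopropyl group, and C9 and C10 a cis-diol. The six stereocentres are contiguous (C10–C9–C5–C4–C3 along the large ring, C8 on C4) and read 3S, 4S, 5S, 8R, 9S, 10R. H4 and the C5 methyl are trans (trans ring fusion); O3, O9 and O10 lie on the face of the seven-membered ring opposite the methyl group; the C8 hydroxyl is cis to the C3 arm and the isopropyl group anti to it. The fragile parts are the tertiary C8 carbinol (acid-induced dehydration), the allylic C10 alcohol next to the C1 methylene (ionisation, alkene migration), the ester (base) and the 1,1-disubstituted alkene, which rules out hydrogenolysis. The real difficulty is the quaternary C5 flanked by stereocentres on both sides (C4 and C9), together with the fully substituted C8 and the trans-fused seven-membered ring. The key step uses two retrons that meet at C3: C8(OH)–C4–C3(O) is a β-hydroxy ether (enol ether C4=C3 added to a C8 ketone), and C3(O)–C2–C1(=CH2) is a homoallylic ether (2-(silylmethyl)allyl unit on C10 added to C3). The oxocarbenium ion left at C3 by the first bond formation is the electrophile for the second.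

## Logic of the disconnections

26 ⇒ 25 ⇒ 23 ⇒ 22. No skeletal bond is cut, only the ketal C–O bonds at O9/O10, the acyl–O3 bond and the benzyl–O3 bond. The acid-labile diol stays masked to the end and the base-labile ester goes on late. This leaves 22 with one free (tertiary) hydroxyl and a marked O3. The forward steps must acylate the secondary C3–OH of 23 in preference to the tertiary C8–OH, remove the benzylic ether oxidatively (the alkene forbids hydrogenolysis), and hydrolyse the ketal of 25 without touching the ester, the tertiary carbinol or the allylic system.

22 ⇒ 20. The C4–C8 and C2–C3 bonds are cut. Both rings and the stereocentres C3, C4 and C8 disappear, leaving an open chain whose only stereocentres are C5, C9 and C10. The forward step must make the enol ether, not the allylsilane, attack the ketone, must leave the ketal and the benzylic ether intact under Lewis acid, and must set three centres under control of the C5 quaternary centre and the chain geometry.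

20 ⇒ 19. The C3–O bond of the enol ether is cut. An alkenyl iodide can be made with defined E geometry and is stable to acid, so the acid-sensitive enol ether appears only in the last step before the cascade. The forward C–O coupling must retain the alkene geometry and run under non-acidic conditions that spare the ketone and the allylsilane.

19 ⇒ 18 ⇒ 17. The C8 ketone is returned to its ketal, and the C4=C3 bond is cut back to a neopentyl aldehyde plus a one-carbon unit. The aldehyde has no α-hydrogen, so it is configurationally safe. The olefination must be E-selective, and the ketal must later be removed in the presence of the diol ketal and the allylsilane.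

17 ⇒ 16 ⇒ 13 + 14. After an oxidation-level change at C4, the C1–CH2Si and C1=CH2 bonds are cut; both carbons come from 14, which adds twice to the lactone carbonyl C1. One operation on a compound with no other carbonyl group then gives the allylsilane and releases O4 as the hydroxyl needed next. The C8 ketone must therefore be masked, and the Peterson elimination must be mild.

13 ⇒ 11 ⇒ 10. No C–C bond is cut. The carbonyl is moved from C1 to C4 through the diol, because C5 can only be built α to a carbonyl whereas the allylsilane needs the carbonyl at C1. The oxidative lactonisation of 11 must start at the less hindered CH2OH (C1) and not at the neopentyl one (C4).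

10 ⇒ 8 ⇒ 3 + 6. The C5–CH3 bond is cut first, then C5–C6. Both bonds are made by enolate alkylation inside a cis-fused bicyclic lactone, so the last electrophile enters anti to the dioxolane; introducing the chain first and methyl second places methyl trans to O9 as required. Compound 3 then has only the two sugar-derived centres. The enolates must alkylate faster than they expel O9.

6 ⇒ 4 and 3 ⇒ 2 ⇒ 1. In 6 the C–I bond and the ketal C–O bonds are cut back to the enone 4 (conjugate addition of iodide, ketalisation). In 3 the lactone oxidation level and the diol ketal are removed to reach 1, whose C3 and C4 are C9 and C10 of 26 in the correct absolute sense.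

## Other disconnections considered

Alternative 1: the seven-membered ring is cut at C1–C2 and C5–C9 (formal 4+3). In the forward step Rh2(S-PTAD)4, a chiral carboxylate dimer of divalent rhodium, decomposes the siloxyvinyl diazo ester A3. The carbenoid cyclopropanates the vinyl group of diene A2, and the cis-divinylcyclopropane undergoes Cope rearrangement to the cycloheptadiene A1.
- In its favour: it is convergent, catalytic and enantioselective, and it makes the ring and the C5 quaternary centre from achiral compounds. The reaction class is well established, so on mechanistic security it is the better of the two plans.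
- Hydroboration of the C3=C4 alkene of A1 from the face away from the angular methyl should deliver H4 and O3 with the relationship needed in 26; on that pair it is the equal of the chosen cascade.
- Against it: A1 holds one of the six stereocentres. The Cope step must engage the fully substituted ring carbon. C9 is an unactivated CH2 between C5 and the C10 enol ether, and enolisation of the derived keto ester runs toward C1, so the C9 oxygen has no obvious entry.
- C1 must also be taken from ester to methylene, C10 reduced and C8 alkylated with an isopropyl nucleophile.
- Comparison: A1 is reached in fewer steps than 22, but 22 is three steps from 26, while A1 needs a long series of redox and stereo-setting steps. The chosen plan is more economical after the key step and less secure in the key step itself.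

Alternative 2: the cuts are C5–C9 and C3–C4, with no ring closure. In the forward step a chiral N-heterocyclic carbene copper catalyst made from Cu(OTf)2 adds the silylvinyl group of alane A7 to enone A5, and the aluminium enolate is trapped by aldehyde A6 to give the anti-aldol A4.
- In its favour: three stereocentres (C5, C4, C3) and two C–C bonds come from one catalytic step on cheap achiral inputs. For the creation of C5 this is shorter than, and in enantiocontrol the equal of, the sugar-based two-step alkylation chosen here. The C4/C5 and C3/C4 relationships follow well-understood enolate and aldol models, better precedented than the cascade.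
- Against it: the seven-membered ring still has to be closed, by metathesis between a 1,1-disubstituted vinylsilane and the terminal alkene, which would give a trans-fused ring and is demanding.
- In A4, C1 is a plain CH2 and C10 has no oxygen, so the methylene and the cis-diol must be built afterwards.
- The C8 ketone must accept an isopropyl nucleophile next to a β-hydroxyl, with retro-aldol as a threat.
- Comparison: the front end is shorter and catalytic, but the ring, C8, C9, C10 and the C1 methylene remain. The chosen plan has a longer front end but delivers both rings and the complete oxygen pattern in its key step.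

Alternative 3: the cut is C1–C10. In the forward step Ni(cod)2 (zerovalent nickel) with an N-heterocyclic carbene ligand and Et3SiH couples the aldehyde and the alkyne of ynal A9 through an oxanickelacycle to the tris(triethylsilyl) ether A8.
- In its favour: the ring closes last on a fully functionalised substrate under neutral conditions that tolerate the ester. The alkene position and the C10 silyl ether follow from the mechanism. A8 is one deprotection from 26, against three steps from 22, so on the endgame it is better than the chosen plan.
- Against it: a seven-membered exo closure onto a neopentyl α-silyloxy aldehyde is at the edge of the method.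
- C10 must be set cis to O9 by 1,2-induction alone.
- The whole stereochemical load (C3, C4, C5, C8, C9 on a cyclopentane, with the ester already in place) is moved into A9, for which this cut offers no simplification, and its aldehyde is epimerisable.
- Comparison: mechanism and endgame are equal or better; structure-building power and overall step economy are lower, because A9 needs a separate long synthesis of the cyclopentane core that the chosen cascade creates in passing.

Key step: step 13

Remarks on the chemistry:
- The configurations of 20, 22 and 26 were compared centre by centre and agree (5S, 9S, 10R in the chain; 3S, 4S, 8R added by the cascade), so none was altered. The erythro C9/C10 pair with C9 on the quaternary carbon corresponds to C3/C4 of a 2-deoxy-D-pentose, which fixes the D series.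
- Compound 1 is the commercial pyranose, written as its open-chain form. Compound 4 is taken as the commercial stabilised liquid.
- Compound 8 is drawn as its expected major C5 epimer; both epimers give the same enolate 9.

## Steps

Step 1
Reactants: 1 2-deoxy-D-ribose
Product: 2 2-deoxy-3,4-O-isopropylidene-D-erythro-pentopyranose (cis-fused dioxolane on O3/O4; anomer mixture)
Conditions: 2-methoxypropene, PPTS (cat.), EtOAc, 0 °C → rt
Reagents that add atoms: 2-methoxypropene, C=C(C)OC
Why: Acid-catalysed ketalisation of the only cis-vicinal diol of the pyranose form (O3/O4) gives the cis-fused dioxolane; these two carbons become C9 and C10 unchanged.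

Step 2
Reactants: 2 2-deoxy-3,4-O-isopropylidene-D-erythro-pentopyranose
Product: 3 2-deoxy-3,4-O-isopropylidene-D-erythro-pentono-1,5-lactone (carbonyl = C4, α-CH2 = C5, ring CH2O = C1)
Conditions: TEMPO (cat.), PhI(OAc)2, CH2Cl2, rt
Reagents that add atoms: none
Why: Oxoammonium oxidation of a lactol to the lactone; no stereocentre is involved.

Step 3
Reactants: 4 4-methylpent-1-en-3-one
Product: 6 2-(2-iodoethyl)-2-(propan-2-yl)-1,3-dioxolane, via β-iodo silyl enol ether 5 (not isolated)
Conditions: NaI, Me3SiCl, MeCN, 0 °C; then ethane-1,2-diol, rt
Reagents that add atoms: sodium iodide, [Na+].[I-]; ethane-1,2-diol, OCCO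
Why: Me3SiI formed in the flask adds 1,4 to the enone, and the glycol converts the silyl enol ether into the ketal (conjugate hydroiodination–ketalisation of an enone); the ketone stays masked until step 11.

Step 4
Reactants: 3 2-deoxy-3,4-O-isopropylidene-D-erythro-pentono-1,5-lactone; 6 2-(2-iodoethyl)-2-(propan-2-yl)-1,3-dioxolane
Product: 8 lactone 3 bearing at C5 the 2-(2-isopropyl-1,3-dioxolan-2-yl)ethyl chain (chain trans to the dioxolane), via lithium enolate 7 (not isolated)
Conditions: LiN(iPr)2 (LDA), THF, −78 °C; then 6, DMPU, −78 → −40 °C
Reagents that add atoms: none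
Why: SN2 alkylation of a lactone lithium enolate by a primary iodide, entering on the face away from the cis-fused dioxolane; the C5 configuration is of no consequence because C5 is enolised again in step 5, and low temperature with a polar additive keeps alkylation ahead of β-elimination of O9.

Step 5
Reactants: 8 C5-monoalkylated lactone
Product: 10 lactone with quaternary C5 (methyl trans to O9 and the ketal chain cis to O9), via lithium enolate 9 (not isolated)
Conditions: LiN(iPr)2, THF, −78 °C; then MeI, DMPU, −78 → −40 °C
Reagents that add atoms: iodomethane, CI
Why: Diastereoselective α-alkylation of a β-alkoxy lactone enolate: iodomethane approaches the trisubstituted enolate anti to the adjacent C9–O bond, on the convex face of the cis-fused bicycle, so methyl ends trans to O9, which is the C5 configuration of 26.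

Step 6
Reactants: 10 lactone with quaternary C5
Product: 11 diol (C4H2OH on C5 and C1H2OH on C10; dioxolane and ketal intact)
Conditions: LiAlH4, THF, 0 °C → rt
Reagents that add atoms: none
Why: Hydride reduction of a lactone to the 1,5-diol; ketals are inert and no stereocentre is touched.

Step 7
Reactants: 11 diol
Product: 13 δ-lactone with carbonyl at C1 and ring oxygen on C4 (dioxolane cis-fused at C9/C10), via lactol 12 (not isolated)
Conditions: TEMPO (20 mol%), PhI(OAc)2 (2.5 equiv), CH2Cl2, rt
Reagents that add atoms: none
Why: Oxoammonium oxidation is sensitive to hindrance, so the CH2OH next to the dioxolane (C1) should be oxidised before the neopentyl CH2OH (C4); the hydroxy aldehyde closes to lactol 12, which is oxidised again (chemoselective oxidative lactonisation of a 1,5-diol).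

Step 8
Reactants: 13 δ-lactone with carbonyl at C1; 14 (trimethylsilyl)methylmagnesium chloride
Product: 16 allylsilane alcohol [C10–C(=CH2)CH2SiMe3 and free C4H2OH], via bis(silylmethyl)carbinol 15 (not isolated)
Conditions: 14 (4 equiv), CeCl3 (4 equiv), THF, −78 °C → rt; then SiO2, CH2Cl2, rt
Reagents that add atoms: none
Why: The non-basic organocerium reagent adds twice to the lactone carbonyl, and silica-promoted Peterson elimination of one Me3SiOH from carbinol 15 leaves the 2-substituted allylsilane; ring opening releases O4 as the primary alcohol.

Step 9
Reactants: 16 allylsilane alcohol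
Product: 17 aldehyde (C4HO on quaternary C5)
Conditions: Dess–Martin periodinane, pyridine, CH2Cl2, 0 °C → rt
Reagents that add atoms: none
Why: Buffered periodinane oxidation of a neopentyl primary alcohol; the allylsilane and ketals tolerate it, and the aldehyde has no α-hydrogen and cannot epimerise.

Step 10
Reactants: 17 aldehyde
Product: 18 (E)-alkenyl iodide (C5–C4H=C3H–I)
Conditions: CrCl2 (6 equiv), CHI3 (2 equiv), THF/1,4-dioxane, 0 °C → rt
Reagents that add atoms: iodoform, IC(I)I
Why: Takai olefination: the gem-dichromium carbenoid from iodoform adds to the aldehyde and eliminates anti-periplanar, which favours the E isomer strongly for α-branched aldehydes; the allylsilane and ketals are inert to it.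

Step 11
Reactants: 18 (E)-alkenyl iodide
Product: 19 keto alkenyl iodide (free C8 isopropyl ketone)
Conditions: PPTS (cat.), acetone/H2O (20:1), 40 °C
Reagents that add atoms: water, O
Why: Acid-catalysed ketal exchange in wet acetone removes the ethylene ketal of the ketone while the diol ketal is maintained by the solvent; the alkenyl iodide is acid-stable and a 2-substituted allylsilane tolerates pyridinium tosylate.

Step 12
Reactants: 19 keto alkenyl iodide
Product: 20 open-chain keto (E)-enol ether allylsilane (C5–C4H=C3H–O–CH2C6H4OMe; 5S,9S,10R)
Conditions: CuI (10 mol%), 3,4,7,8-tetramethyl-1,10-phenanthroline (20 mol%), Cs2CO3, 4-methoxybenzyl alcohol (2 equiv), toluene, 80 °C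
Reagents that add atoms: 4-methoxybenzyl alcohol, COc1ccc(CO)cc1
Why: Ullmann-type copper-catalysed C–O coupling of an alkenyl iodide with a primary alcohol proceeds with retention of alkene geometry, so the E-iodide gives the E-enol ether; the basic, non-acidic medium preserves the enol ether and the allylsilane.

Step 13
Reactants: 20 open-chain keto (E)-enol ether allylsilane
Product: 22 bicyclic C3 p-methoxybenzyl ether with C8 carbinol and 9,10-O-isopropylidene group, via oxocarbenium titanium aldolate 21 (not isolated)
Conditions: TiCl4 (1.5 equiv), 2,6-di-tert-butyl-4-methylpyridine (2 equiv), CH2Cl2, −78 °C; then sat. aq. NaHCO3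
Reagents that add atoms: none
Why: Proposed new method: TiCl4 binds the C8 ketone, the enol ether attacks it through C4 (C4–C8, 5-(enolexo)-exo-trig), and the titanium aldolate 21 carries a C3 oxocarbenium ion that the =CH2 terminus of the 2-(silylmethyl)allyl unit captures (C2–C3, 7-endo-trig at the allylsilane alkene and exo at C3=O+), loss of Me3Si to chloride leaving the C1 methylene; the closest known reactions are Lewis-acid additions of alkyl enol ethers to carbonyl groups whose oxocarbenium ion is trapped by a tethered allylsilane (Mukaiyama aldol–Prins cascades) and intramolecular Hosomi–Sakurai closures of seven-membered rings, here joined on one chain with a ketone acceptor. C4: the oxocarbenium arm should settle on the methyl face of the quaternary C5, away from the bulky dioxolanyl (C9) arm, which is the trans ring fusion. C8: in the synclinal transition state the isopropyl group avoids the C3 arm and the titanium-bound oxygen lies next to the developing positive charge, so the hydroxyl ends cis to C3. C3: the allylsilane, delivered from the C5 side, should attack anti to the C4–C8 bond with the benzyloxy group equatorial (anti to C4–C5), which places O3 cis to H4. The step needs chemoselectivity between the two π-nucleophiles and between ketone and ketal: the enol ether reaches C8 through a five-membered transition state whereas the allylsilane would need an eight-membered one, and at −78 °C carbonyl activation should outpace ionisation of the dioxolane. The hindered pyridine removes adventitious HCl, which would protonate the enol ether or the allylsilane, and the cis-dioxolane holds C5 and C1 syn so that C2 can reach C3.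

Step 14
Reactants: 22 bicyclic C3 p-methoxybenzyl ether
Product: 23 bicyclic diol (free C3–OH and C8–OH; 9,10-O-isopropylidene)
Conditions: DDQ (1.3 equiv), CH2Cl2/pH 7 phosphate buffer (10:1), 0 °C
Reagents that add atoms: none
Why: Oxidative cleavage of a p-methoxybenzyl ether by DDQ; the 1,1-disubstituted alkene and the ketal are inert, and the aqueous buffer intercepts the benzylic cation before the neighbouring tertiary hydroxyl can.

Step 15
Reactants: 23 bicyclic diol; 24 3-methylbutanoyl chloride
Product: 25 C3 3-methylbutanoate with 9,10-O-isopropylidene group
Conditions: 24 (1.5 equiv), pyridine, DMAP (cat.), CH2Cl2, 0 °C → rt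
Reagents that add atoms: none
Why: DMAP-catalysed acylation of the secondary C3–OH; the tertiary C8–OH, flanked by isopropyl and the ring fusion, does not acylate under these conditions.

Step 16
Reactants: 25 C3 3-methylbutanoate acetonide
Product: 26 target (3S,4S,5S,8R,9S,10R)
Conditions: AcOH/H2O (4:1), 40 °C
Reagents that add atoms: none
Why: Mild aqueous acid hydrolysis of the isopropylidene ketal; the ester, the exocyclic alkene and the tertiary carbinol tolerate dilute acetic acid, and no stereocentre is affected.

## Compound list

1 | 2-deoxy-D-ribose (commercial pyranose, written as the open-chain (3S,4R)-aldehyde) | O=CC[C@H](O)[C@@H](CO)O | starting material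
2 | 2-deoxy-3,4-O-isopropylidene-D-erythro-pentopyranose (anomer mixture) | OC1C[C@@H]2OC(C)(C)O[C@@H]2CO1 | intermediate
3 | 2-deoxy-3,4-O-isopropylidene-D-erythro-pentono-1,5-lactone | O=C1C[C@@H]2OC(C)(C)O[C@@H]2CO1 | intermediate
4 | 4-methylpent-1-en-3-one | CC(C)C(=O)C=C | starting material
5 | (Z)-[(1-iodo-4-methylpent-2-en-3-yl)oxy]trimethylsilane | CC(C)C(/O[Si](C)(C)C)=C/CI | intermediate
6 | 2-(2-iodoethyl)-2-(propan-2-yl)-1,3-dioxolane | CC(C)C1(CCI)OCCO1 | intermediate
7 | lithium enolate of lactone 3 | [Li+].[O-]C1=C[C@@H]2OC(C)(C)O[C@@H]2CO1 | intermediate
8 | lactone 3 with the 2-(2-isopropyl-1,3-dioxolan-2-yl)ethyl chain at C5, trans to the dioxolane | O=C1[C@@H](CCC3(C(C)C)OCCO3)[C@@H]2OC(C)(C)O[C@@H]2CO1 | intermediate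
9 | lithium enolate of lactone 8 | [Li+].[O-]C1=C(CCC3(C(C)C)OCCO3)[C@@H]2OC(C)(C)O[C@@H]2CO1 | intermediate
10 | lactone with quaternary C5 (methyl trans to O9, ketal chain cis to O9) | O=C1[C@](C)(CCC3(C(C)C)OCCO3)[C@@H]2OC(C)(C)O[C@@H]2CO1 | intermediate
11 | diol from reduction of 10 (C4H2OH and C1H2OH) | OC[C@](C)(CCC3(C(C)C)OCCO3)[C@@H]2OC(C)(C)O[C@@H]2CO | intermediate
12 | lactol from oxidation of C1 of 11 (ring oxygen on C4; anomer mixture) | OC1OC[C@](C)(CCC3(C(C)C)OCCO3)[C@@H]2OC(C)(C)O[C@H]12 | intermediate
13 | δ-lactone with carbonyl at C1 and ring oxygen on C4 | O=C1OC[C@](C)(CCC3(C(C)C)OCCO3)[C@@H]2OC(C)(C)O[C@H]12 | intermediate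
14 | (trimethylsilyl)methylmagnesium chloride | C[Si](C)(C)C[Mg]Cl | starting material
15 | bis[(trimethylsilyl)methyl]carbinol at C1 with free C4H2OH | OC[C@](C)(CCC3(C(C)C)OCCO3)[C@@H]2OC(C)(C)O[C@@H]2C(O)(C[Si](C)(C)C)C[Si](C)(C)C | intermediate
16 | allylsilane alcohol (C10–C(=CH2)CH2SiMe3, C4H2OH) | OC[C@](C)(CCC3(C(C)C)OCCO3)[C@@H]2OC(C)(C)O[C@@H]2C(=C)C[Si](C)(C)C | intermediate
17 | allylsilane aldehyde (C4HO on quaternary C5) | O=C[C@](C)(CCC3(C(C)C)OCCO3)[C@@H]2OC(C)(C)O[C@@H]2C(=C)C[Si](C)(C)C | intermediate
18 | (E)-alkenyl iodide with C8 ethylene ketal | I/C=C/[C@](C)(CCC3(C(C)C)OCCO3)[C@@H]2OC(C)(C)O[C@@H]2C(=C)C[Si](C)(C)C | intermediate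
19 | (E)-alkenyl iodide with free C8 isopropyl ketone | I/C=C/[C@](C)(CCC(=O)C(C)C)[C@@H]2OC(C)(C)O[C@@H]2C(=C)C[Si](C)(C)C | intermediate
20 | open-chain keto (E)-p-methoxybenzyl enol ether allylsilane with 9,10-O-isopropylidene group (5S,9S,10R) | CC(C)C(=O)CC[C@@](C)(/C=C/OCc1ccc(OC)cc1)[C@@H]2OC(C)(C)O[C@@H]2C(=C)C[Si](C)(C)C | intermediate
21 | cyclopentane titanium aldolate with C3 oxocarbenium ion (zwitterion) | COc1ccc(C[O+]=C[C@@H]2[C@](C)(CC[C@@]2(O[Ti-](Cl)(Cl)(Cl)Cl)C(C)C)[C@@H]3OC(C)(C)O[C@@H]3C(=C)C[Si](C)(C)C)cc1 | intermediate
22 | bicyclic C3 p-methoxybenzyl ether, C8 carbinol, 9,10-O-isopropylidene (3S,4S,5S,8R,9S,10R) | C=C1C[C@H](OCc2ccc(OC)cc2)[C@@H]3[C@](C)(CC[C@@]3(O)C(C)C)[C@@H]4OC(C)(C)O[C@H]14 | intermediate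
23 | bicyclic C3,C8-diol with 9,10-O-isopropylidene group | C=C1C[C@H](O)[C@@H]3[C@](C)(CC[C@@]3(O)C(C)C)[C@@H]4OC(C)(C)O[C@H]14 | intermediate
24 | 3-methylbutanoyl chloride | CC(C)CC(=O)Cl | starting material
25 | C3 3-methylbutanoate with 9,10-O-isopropylidene group | C=C1C[C@H](OC(=O)CC(C)C)[C@@H]3[C@](C)(CC[C@@]3(O)C(C)C)[C@@H]4OC(C)(C)O[C@H]14 | intermediate
26 | CNP0204264.1 (3S,4S,5S,8R,9S,10R) | C=C1C[C@H](OC(=O)CC(C)C)[C@@H]2[C@](C)(CC[C@@]2(O)C(C)C)[C@H](O)[C@@H]1O | target

## Step count and least certain steps

Total step count: 16 (step 3 prepares the side-chain iodide 6). Longest linear sequence: 15 steps (steps 1, 2 and 4–16, from 1 to 26).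

Step 13 (key step, proposed new method). The most likely failure is that the seven-membered closure is outrun by collapse of the C3 oxocarbenium ion of 21: loss of the p-methoxybenzyl group to chloride, loss of H4 back to an enol ether, or retro-aldol. A 2-substituted allylsilane closing a seven-membered ring is slower than these unimolecular exits. Two further leaks are ionisation of the dioxolane next to the allylsilane, and attack of the enol ether on the wrong face at C4, after which O9 can reach C3. The fallback uses known reactions only, sets out from 20 and returns at 23:
- The enol ether of 20 is hydrolysed (PPTS, wet acetone, as in step 11) to the keto aldehyde F1.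
- An amine-catalysed intramolecular aldol addition (pyrrolidine/AcOH, enamine of the aldehyde onto the C8 ketone, 5-(enolexo)) gives the β-hydroxy aldehyde F2. The conditions are reversible and should favour the arrangement in which the C9 arm, the formyl group and the isopropyl group are mutually trans.
- A chelation-controlled intramolecular Hosomi–Sakurai reaction of F2 (SnCl4, CH2Cl2, −78 °C) closes C2–C3 and gives 23 directly, so step 14 is not needed.

Step 4. The most likely failure is β-elimination of the C9 oxygen from enolate 7 before alkylation, because the unactivated, γ-branched iodide 6 reacts slowly at the temperatures at which the enolate is stable. The fallback replaces the enolate SN2 by a conjugate addition, sets out from 3 and returns at 8: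
- Lactone 3 is converted with LiN(iPr)2/Me3SiCl at −78 °C (internal quench) into the silyl ketene acetal F3.
- A Mukaiyama–Michael addition of F3 to enone 4 (Sc(OTf)3 cat., CH2Cl2, −78 °C) gives the keto lactone F4.
- Silyl-transfer ketalisation of F4 with 1,2-bis(trimethylsilyloxy)ethane and catalytic Me3SiOTf at −78 °C gives 8.

Step 7. The most likely failure is poor site selectivity between the two primary hydroxyls: oxidation starting at the neopentyl C4–OH returns a lactone of type 10. Epimerisation at C10 of the intermediate α-alkoxy aldehyde is a lesser risk. The fallback avoids differentiating a diol, sets out from 10 and returns at 18 (it bypasses steps 6–10):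
- DIBAL-H (−78 °C) reduces 10 to the lactol F5.
- Takai olefination of the lactol (CrCl2, CHI3) gives the hydroxy alkenyl iodide F6.
- Oxidation (TEMPO, PhI(OAc)2, MeCN/H2O) gives the acid F7, and Me3SiCHN2 gives the methyl ester F8.
- Reagent 14 with CeCl3 adds twice to give the carbinol F9, and silica-promoted Peterson elimination gives 18.

Step 12. The most likely failure is slow C–O coupling at the temperature required, which allows base-mediated dehydrohalogenation of the alkenyl iodide to the alkyne or enolisation and condensation of the ketone. The fallback makes the enol ether by olefination, sets out from 17 and returns at 20 (it bypasses steps 10–12):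
- The ketal of 17 is exchanged (PPTS, wet acetone) to give the keto aldehyde F10.
- A Wittig reaction with [(4-methoxybenzyloxy)methyl]triphenylphosphonium chloride and KN(SiMe3)2 (THF, −78 → 0 °C) should select the aldehyde over the hindered ketone and give 20 together with its Z isomer F11, which is removed by chromatography on base-washed silica.

## Further compounds

F1 | step 13 | keto aldehyde from hydrolysis of the enol ether of 20 (C3HO–C4H2 on C5) | O=CC[C@](C)(CCC(=O)C(C)C)[C@@H]1OC(C)(C)O[C@@H]1C(=C)C[Si](C)(C)C
F2 | step 13 | cyclopentane β-hydroxy aldehyde (C4–C8 bond formed, formyl on C4 trans to the C9 arm, C8 hydroxyl cis to formyl) | O=C[C@@H]1[C@](C)(CC[C@@]1(O)C(C)C)[C@@H]2OC(C)(C)O[C@@H]2C(=C)C[Si](C)(C)C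
F3 | step 4 | trimethylsilyl ketene acetal of lactone 3 | C[Si](C)(C)OC1=C[C@@H]2OC(C)(C)O[C@@H]2CO1
F4 | step 4 | lactone 3 with a 4-methyl-3-oxopentyl chain at C5 (trans to the dioxolane) | O=C1[C@@H](CCC(=O)C(C)C)[C@@H]2OC(C)(C)O[C@@H]2CO1
F5 | step 7 | lactol from reduction of 10 (anomer mixture) | OC1OC[C@H]2OC(C)(C)O[C@H]2[C@@]1(C)CCC3(C(C)C)OCCO3
F6 | step 7 | (E)-alkenyl iodide with free C1H2OH and C8 ethylene ketal | I/C=C/[C@](C)(CCC3(C(C)C)OCCO3)[C@@H]2OC(C)(C)O[C@@H]2CO
F7 | step 7 | (E)-alkenyl iodide C1 carboxylic acid | I/C=C/[C@](C)(CCC3(C(C)C)OCCO3)[C@@H]2OC(C)(C)O[C@@H]2C(=O)O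
F8 | step 7 | (E)-alkenyl iodide C1 methyl ester | I/C=C/[C@](C)(CCC3(C(C)C)OCCO3)[C@@H]2OC(C)(C)O[C@@H]2C(=O)OC
F9 | step 7 | (E)-alkenyl iodide bis[(trimethylsilyl)methyl]carbinol at C1 | I/C=C/[C@](C)(CCC3(C(C)C)OCCO3)[C@@H]2OC(C)(C)O[C@@H]2C(O)(C[Si](C)(C)C)C[Si](C)(C)C
F10 | step 12 | keto aldehyde (C4HO on C5, free C8 ketone, allylsilane) | O=C[C@](C)(CCC(=O)C(C)C)[C@@H]2OC(C)(C)O[C@@H]2C(=C)C[Si](C)(C)C
F11 | step 12 | (Z)-enol ether isomer of 20 | CC(C)C(=O)CC[C@@](C)(/C=C\OCc1ccc(OC)cc1)[C@@H]2OC(C)(C)O[C@@H]2C(=C)C[Si](C)(C)C
A1 | alternative 1 | bicyclic cycloheptadiene silyl enol ether ester with C5 quaternary centre and C8 ethylene ketal | COC(=O)C1=C(O[Si](C)(C)C(C)(C)C)C[C@@]2(C)CCC3(OCCO3)C2=CC1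
A2 | alternative 1 | 6-ethenyl-7-methyl-1,4-dioxaspiro[4.4]non-6-ene | C=CC1=C(C)CCC12OCCO2
A3 | alternative 1 | methyl 3-(tert-butyldimethylsilyloxy)-2-diazobut-3-enoate | COC(=O)C(=[N+]=[N-])C(=C)O[Si](C)(C)C(C)(C)C
A4 | alternative 2 | anti-aldol cyclopentanone with C5 quaternary centre and 1-(trimethylsilyl)ethenyl group | C=CCC[C@H](O)[C@@H]1[C@](C)(CCC1=O)C(=C)[Si](C)(C)C
A5 | alternative 2 | 3-methylcyclopent-2-en-1-one | CC1=CC(=O)CC1
A6 | alternative 2 | pent-4-enal | C=CCCC=O
A7 | alternative 2 | bis(2-methylpropyl)[1-(trimethylsilyl)ethenyl]alumane | C=C([Si](C)(C)C)[Al](CC(C)C)CC(C)C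
A8 | alternative 3 | tris(triethylsilyl) ether of 26 (O8, O9, O10) | C=C1C[C@H](OC(=O)CC(C)C)[C@@H]2[C@](C)(CC[C@@]2(O[Si](CC)(CC)CC)C(C)C)[C@H](O[Si](CC)(CC)CC)[C@@H]1O[Si](CC)(CC)CC
A9 | alternative 3 | cyclopentane ynal (C10 aldehyde, C1 terminal alkyne, O8 and O9 triethylsilyl ethers, C3 ester) | C#CC[C@H](OC(=O)CC(C)C)[C@@H]1[C@](C)(CC[C@@]1(O[Si](CC)(CC)CC)C(C)C)[C@H](O[Si](CC)(CC)CC)C=O
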